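**Retrosynthetic overview**

1. Target ⇒ six-fold O-dealkylation and methylation of the C3 acid ⇒ carboxylate-directed C4–H olefination of a trans-2-aryl-2,3-dihydrobenzofuran-3-carboxylic acid with the acrylate of protected (R)-danshensu, whose stereocentre is bought.
2. That acid ⇒ O-benzylation, desilylation and oxidation of a trans-2-aryl-3-(silyloxymethyl)-2,3-dihydrobenzofuran-7-ol.
3. Feature used: in ring B the C7 hydroxyl is ortho to C7a, the carbon that carries the ring oxygen O1. This O1–C7a–C7–OH array is what remains when a furan is converted into a phenol by an alkyne tethered through oxygen.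
4. Key disconnection: C3a–C7a and C6–C7, with the furan oxygen moving to C7, back to the ethynyl ether of a syn-1-aryl-2-(2-furyl)propane-1,3-diol mono-silyl ether. The dihydrofuran ring and ring B form together, last, from a bought furan.
5. The syn diol ⇒ auxiliary-controlled syn-aldol of a 2-furylacetyl oxazolidinone with 3,4-bis(benzyloxy)benzaldehyde, which sets C2 and C3 (syn in the chain becomes trans in the ring).

Key step: step 7

Remark: benzofuran numbering (O1, C2, C3, C3a, C4–C7, C7a) is used for all bicyclic compounds. The dihydroxyphenyl-lactic acid building block, usually sold as its sodium salt, is drawn and used as the free acid. The lactate half is protected with 4-methoxybenzyl (PMB) groups rather than benzyl so that its ester is released in the final step at −78 °C.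

**Route**

Step 1
Reactants: 1 2-(furan-2-yl)acetic acid; 2 (S)-4-benzyl-1,3-oxazolidin-2-one
Product: 4 (S)-4-benzyl-3-[2-(furan-2-yl)acetyl]-1,3-oxazolidin-2-one, via mixed pivalic anhydride 3 (not isolated)
Conditions: PivCl, Et3N, THF, −20 °C; then 2, LiCl, −20 °C to rt
Reagents that add atoms: none
Why: N-acylation of the oxazolidinone through the mixed pivalic anhydride (LiCl/Et3N variant) should occur at the unhindered furylacetyl carbonyl with pivalate as the leaving group, and touches no stereocentre.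

Step 2
Reactants: 4 (S)-4-benzyl-3-[2-(furan-2-yl)acetyl]-1,3-oxazolidin-2-one; 5 3,4-bis(benzyloxy)benzaldehyde
Product: 8 (S)-4-benzyl-3-[(2R,3S)-3-[3,4-bis(benzyloxy)phenyl]-2-(furan-2-yl)-3-hydroxypropanoyl]-1,3-oxazolidin-2-one, via Z-boron enolate 6 (not isolated), via boron aldolate 7 (not isolated)
Conditions: n-Bu2BOTf, Et3N, CH2Cl2, −78 to 0 °C; then 5, −78 to 0 °C; then pH 7 buffer, MeOH, 30% H2O2, 0 °C
Reagents that add atoms: none
Why: Evans syn-aldol reaction, in which soft enolisation gives the Z-boron enolate 6 and this adds to the aldehyde through a closed Zimmerman–Traxler chair on the enolate face away from the auxiliary benzyl group (imide dipoles opposed), so the auxiliary sets both new stereocentres as (2R,3S), syn, before oxidative release of aldolate 7.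

Step 3
Reactants: 8 (S)-4-benzyl-3-[(2R,3S)-3-[3,4-bis(benzyloxy)phenyl]-2-(furan-2-yl)-3-hydroxypropanoyl]-1,3-oxazolidin-2-one
Product: 9 (1S,2R)-1-[3,4-bis(benzyloxy)phenyl]-2-(furan-2-yl)propane-1,3-diol
Conditions: LiBH4, MeOH (1 equiv), THF, 0 °C
Reagents that add atoms: none
Why: Reductive cleavage of the N-acyl oxazolidinone by LiBH4 (hydride attack at the exocyclic carbonyl, then reduction of the released aldehyde) should give the 1,3-diol without epimerising the furyl-bearing carbon, and returns the auxiliary.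

Step 4
Reactants: 9 (1S,2R)-1-[3,4-bis(benzyloxy)phenyl]-2-(furan-2-yl)propane-1,3-diol
Product: 10 (1S,2R)-1-[3,4-bis(benzyloxy)phenyl]-2-(furan-2-yl)-3-[(triisopropylsilyl)oxy]propan-1-ol
Conditions: TIPSCl, imidazole, CH2Cl2, 0 °C to rt
Reagents that add atoms: triisopropylsilyl chloride, CC(C)[Si](Cl)(C(C)C)C(C)C
Why: Selective silylation, since the bulky silyl chloride should react at the primary hydroxyl far faster than at the hindered secondary benzylic one.

Step 5
Reactants: 10 (1S,2R)-1-[3,4-bis(benzyloxy)phenyl]-2-(furan-2-yl)-3-[(triisopropylsilyl)oxy]propan-1-ol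
Product: 12 {[(2R,3S)-3-[3,4-bis(benzyloxy)phenyl]-3-{[(E)-1,2-dichloroethenyl]oxy}-2-(furan-2-yl)propyl]oxy}triisopropylsilane, via potassium alkoxide 11 (not isolated)
Conditions: KH, THF, 0 °C; then Cl2C=CHCl, −50 °C to rt
Reagents that add atoms: trichloroethylene, ClC=C(Cl)Cl
Why: Dichlorovinyl ether formation (first half of the trichloroethylene route to ynol ethers), in which the alkoxide dehydrochlorinates trichloroethylene to dichloroacetylene and adds to it in anti fashion, the carbinol C–O bond is not broken so its configuration is kept, and the triisopropylsilyl group is chosen because it migrates slowly to a neighbouring alkoxide.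

Step 6
Reactants: 12 {[(2R,3S)-3-[3,4-bis(benzyloxy)phenyl]-3-{[(E)-1,2-dichloroethenyl]oxy}-2-(furan-2-yl)propyl]oxy}triisopropylsilane
Product: 15 {[(2R,3S)-3-[3,4-bis(benzyloxy)phenyl]-3-(ethynyloxy)-2-(furan-2-yl)propyl]oxy}triisopropylsilane, via chloroethynyl ether 13 (not isolated), via lithium acetylide 14 (not isolated)
Conditions: n-BuLi (2.4 equiv), THF, −78 to −40 °C; MeOH, −78 °C; cold work-up, filtration through Et3N-deactivated silica, used at once
Reagents that add atoms: none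
Why: Elimination–exchange, in which n-BuLi removes the vinyl hydrogen, chloride is lost to give chloroalkyne 13, a second equivalent exchanges chlorine for lithium to give acetylide 14 and methanol protonates it, all at temperatures at which the furan C5–H and the benzylic C–H should not be metalated.

Step 7
Reactants: 15 {[(2R,3S)-3-[3,4-bis(benzyloxy)phenyl]-3-(ethynyloxy)-2-(furan-2-yl)propyl]oxy}triisopropylsilane
Product: 18 (2S,3R)-2-[3,4-bis(benzyloxy)phenyl]-3-{[(triisopropylsilyl)oxy]methyl}-2,3-dihydro-1-benzofuran-7-ol, via fused oxepine 16 (not isolated), via arene oxide 17 (not isolated)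
Conditions: Ph3PAuNTf2 (3 mol%), CH2Cl2, 4 Å MS, 0 °C to rt
Reagents that add atoms: none
Why: Monovalent gold binds the ethynyl ether and polarises it as a ketene-oxonium, so the oxygen-bearing alkyne carbon is attacked by furan C2 in a 5-exo-dig closure (C3a–C7a bond, dihydrofuran ring), the resulting cyclopropyl gold carbene opens the furan to a dienal carbene, and the aldehyde oxygen adds to the carbene carbon to release oxepine 16 and the catalyst. Oxepine 16 should close by a thermal disrotatory 6π electrocyclisation to arene oxide 17 (C6–C7 bond, ring B), which opens and aromatises by hydrogen shift to the phenol. The closest known reaction is the gold-catalysed furan-yne phenol synthesis, including its alkynyl ether variant that gives 2,3-dihydrobenzofuran-7-ols near room temperature. No stereocentre is made: C2 and C3 come from the aldol as spectators, and the syn arrangement of 15 maps onto the trans ring of 18 because no bond at these carbons is broken. The hydroxyl regiochemistry is secured by O1 on C7a, which stabilises only the cation from C6–O cleavage of 17 and so leaves oxygen on C7, while chemoselectivity rests on the furan being more nucleophilic than the catechol ether ring and held at the 5-exo distance, and on the low temperature, which should keep the benzylic ethynyl ether from ionising or rearranging.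

Step 8
Reactants: 18 (2S,3R)-2-[3,4-bis(benzyloxy)phenyl]-3-{[(triisopropylsilyl)oxy]methyl}-2,3-dihydro-1-benzofuran-7-ol
Product: 19 {[(2S,3R)-7-(benzyloxy)-2-[3,4-bis(benzyloxy)phenyl]-2,3-dihydro-1-benzofuran-3-yl]methoxy}triisopropylsilane
Conditions: BnBr, K2CO3, DMF, rt
Reagents that add atoms: benzyl bromide, BrCc1ccccc1
Why: Williamson etherification, in which only the phenol is acidic enough for carbonate, and the benzyl ether protects it from the oxidants of steps 10 and 13.

Step 9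
Reactants: 19 {[(2S,3R)-7-(benzyloxy)-2-[3,4-bis(benzyloxy)phenyl]-2,3-dihydro-1-benzofuran-3-yl]methoxy}triisopropylsilane
Product: 20 [(2S,3R)-7-(benzyloxy)-2-[3,4-bis(benzyloxy)phenyl]-2,3-dihydro-1-benzofuran-3-yl]methanol
Conditions: Bu4NF, THF, 0 °C to rt
Reagents that add atoms: none
Why: Fluoride-induced Si–O cleavage should free the primary alcohol while the benzyl ethers and both stereocentres stay untouched.

Step 10
Reactants: 20 [(2S,3R)-7-(benzyloxy)-2-[3,4-bis(benzyloxy)phenyl]-2,3-dihydro-1-benzofuran-3-yl]methanol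
Product: 22 (2S,3S)-7-(benzyloxy)-2-[3,4-bis(benzyloxy)phenyl]-2,3-dihydro-1-benzofuran-3-carboxylic acid, via aldehyde 21 (not isolated)
Conditions: TEMPO (cat.), PhI(OAc)2 (2.2 equiv), MeCN/H2O, rt
Reagents that add atoms: water, O
Why: Oxoammonium (TEMPO) oxidation with PhI(OAc)2 as terminal oxidant takes the primary alcohol to aldehyde 21 and, through its hydrate, to the acid in one flask under weakly acidic conditions that should not enolise the C3 aldehyde, so the trans relationship is kept.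

Step 11
Reactants: 23 (R)-3-(3,4-dihydroxyphenyl)lactic acid (danshensu)
Product: 24 4-methoxybenzyl (2R)-3-{3,4-bis[(4-methoxybenzyl)oxy]phenyl}-2-hydroxypropanoate
Conditions: PMBCl (3.3 equiv), K2CO3, NaI (cat.), DMF, rt, argon
Reagents that add atoms: 4-methoxybenzyl chloride, COc1ccc(CCl)cc1
Why: Carbonate-mediated O-alkylation (Williamson and carboxylate alkylation) should cap the two phenols and the carboxylate, the un-ionised secondary alcohol staying free and the stereocentre not being involved.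

Step 12
Reactants: 24 4-methoxybenzyl (2R)-3-{3,4-bis[(4-methoxybenzyl)oxy]phenyl}-2-hydroxypropanoate
Product: 25 4-methoxybenzyl (2R)-2-(acryloyloxy)-3-{3,4-bis[(4-methoxybenzyl)oxy]phenyl}propanoate
Conditions: CH2=CHCOCl, i-Pr2NEt, CH2Cl2, −20 to 0 °C
Reagents that add atoms: acryloyl chloride, C=CC(Cl)=O
Why: Acylation of the secondary alcohol with the acid chloride and a hindered amine base at low temperature should give the acrylate without racemising the α-acyloxy ester.

Step 13
Reactants: 22 (2S,3S)-7-(benzyloxy)-2-[3,4-bis(benzyloxy)phenyl]-2,3-dihydro-1-benzofuran-3-carboxylic acid; 25 4-methoxybenzyl (2R)-2-(acryloyloxy)-3-{3,4-bis[(4-methoxybenzyl)oxy]phenyl}propanoate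
Product: 26 (2S,3S)-7-(benzyloxy)-2-[3,4-bis(benzyloxy)phenyl]-4-[(E)-3-{[(2R)-1-[(4-methoxybenzyl)oxy]-3-{3,4-bis[(4-methoxybenzyl)oxy]phenyl}-1-oxopropan-2-yl]oxy}-3-oxoprop-1-en-1-yl]-2,3-dihydro-1-benzofuran-3-carboxylic acid
Conditions: Pd(OAc)2 (5 mol%), Ac-Ile-OH (10 mol%), KHCO3 (2 equiv), O2 (1 atm), t-AmOH, 85 °C; cold 1 M HCl work-up
Reagents that add atoms: none
Why: Carboxylate-directed ortho-C–H olefination of an arylacetic acid (oxidative Heck, Fujiwara–Moritani type, with an amino acid ligand), in which the C3 carboxylate guides divalent palladium to C4, the only free ortho position, through a six-membered palladacycle, acrylate insertion and β-hydride elimination give the E-alkene, oxygen returns zerovalent palladium to the cycle, and the trans C2/C3 arrangement is the thermodynamic one so it should persist.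

Step 14
Reactants: 26 the C4 (E)-cinnamate acid of step 13
Product: 27 methyl (2S,3S)-7-(benzyloxy)-2-[3,4-bis(benzyloxy)phenyl]-4-[(E)-3-{[(2R)-1-[(4-methoxybenzyl)oxy]-3-{3,4-bis[(4-methoxybenzyl)oxy]phenyl}-1-oxopropan-2-yl]oxy}-3-oxoprop-1-en-1-yl]-2,3-dihydro-1-benzofuran-3-carboxylate
Conditions: TMSCHN2, PhMe/MeOH, 0 °C
Reagents that add atoms: trimethylsilyldiazomethane, C[Si](C)(C)C=[N+]=[N-]
Why: Methylation of the only free carboxylic acid by diazomethane generated in the flask from TMSCHN2 and methanol is neutral and should leave every stereocentre and the PMB ester untouched.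

Step 15
Reactants: 27 the methyl ester of step 14
Product: 28 monomethyl lithospermate, (2R)-2-{[(E)-3-[(2S,3S)-2-(3,4-dihydroxyphenyl)-7-hydroxy-3-(methoxycarbonyl)-2,3-dihydro-1-benzofuran-4-yl]prop-2-enoyl]oxy}-3-(3,4-dihydroxyphenyl)propanoic acid
Conditions: BCl3 (excess), C6HMe5, CH2Cl2, −78 °C; MeOH quench, aqueous work-up
Reagents that add atoms: none
Why: Lewis-acid dealkylation with a cation scavenger, in which BCl3 coordinates the ether and ester oxygens, the three benzyl and three 4-methoxybenzyl groups leave as cations that pentamethylbenzene captures, and at −78 °C the methyl ester, the cinnamate, the C2–O1 bond and the three stereocentres should survive; the lactate half carries 4-methoxybenzyl groups so that its ester ionises as readily as the aryl ethers.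

**Compound list**

1 | 2-(furan-2-yl)acetic acid | OC(=O)Cc1ccco1 | starting material
2 | (S)-4-benzyl-1,3-oxazolidin-2-one | O=C1N[C@@H](Cc2ccccc2)CO1 | starting material
3 | 2-(furan-2-yl)acetic pivalic anhydride | CC(C)(C)C(=O)OC(=O)Cc1ccco1 | intermediate (not isolated)
4 | (S)-4-benzyl-3-[2-(furan-2-yl)acetyl]-1,3-oxazolidin-2-one | O=C(Cc1ccco1)N1[C@@H](Cc2ccccc2)COC1=O | intermediate
5 | 3,4-bis(benzyloxy)benzaldehyde | O=Cc1ccc(OCc2ccccc2)c(OCc2ccccc2)c1 | starting material
6 | (Z)-dibutylboron enolate of 4 | CCCCB(CCCC)O/C(=C\c1ccco1)N1[C@@H](Cc2ccccc2)COC1=O | intermediate (not isolated)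
7 | O-dibutylboryl aldolate of 8 | CCCCB(CCCC)O[C@H](c1ccc(OCc2ccccc2)c(OCc2ccccc2)c1)[C@H](c1ccco1)C(=O)N1[C@@H](Cc2ccccc2)COC1=O | intermediate (not isolated)
8 | (S)-4-benzyl-3-[(2R,3S)-3-[3,4-bis(benzyloxy)phenyl]-2-(furan-2-yl)-3-hydroxypropanoyl]-1,3-oxazolidin-2-one | O[C@H](c1ccc(OCc2ccccc2)c(OCc2ccccc2)c1)[C@H](c1ccco1)C(=O)N1[C@@H](Cc2ccccc2)COC1=O | intermediate
9 | (1S,2R)-1-[3,4-bis(benzyloxy)phenyl]-2-(furan-2-yl)propane-1,3-diol | OC[C@H]([C@H](O)c1ccc(OCc2ccccc2)c(OCc2ccccc2)c1)c1ccco1 | intermediate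
10 | (1S,2R)-1-[3,4-bis(benzyloxy)phenyl]-2-(furan-2-yl)-3-[(triisopropylsilyl)oxy]propan-1-ol | CC(C)[Si](C(C)C)(C(C)C)OC[C@H]([C@H](O)c1ccc(OCc2ccccc2)c(OCc2ccccc2)c1)c1ccco1 | intermediate
11 | potassium alkoxide of 10 | CC(C)[Si](C(C)C)(C(C)C)OC[C@H]([C@H]([O-])c1ccc(OCc2ccccc2)c(OCc2ccccc2)c1)c1ccco1.[K+] | intermediate (not isolated)
12 | {[(2R,3S)-3-[3,4-bis(benzyloxy)phenyl]-3-{[(E)-1,2-dichloroethenyl]oxy}-2-(furan-2-yl)propyl]oxy}triisopropylsilane | CC(C)[Si](C(C)C)(C(C)C)OC[C@H]([C@H](O/C(Cl)=C\Cl)c1ccc(OCc2ccccc2)c(OCc2ccccc2)c1)c1ccco1 | intermediate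
13 | chloroethynyl ether corresponding to 15 | CC(C)[Si](C(C)C)(C(C)C)OC[C@H]([C@H](OC#CCl)c1ccc(OCc2ccccc2)c(OCc2ccccc2)c1)c1ccco1 | intermediate (not isolated)
14 | lithium acetylide of 15 | CC(C)[Si](C(C)C)(C(C)C)OC[C@H]([C@H](OC#C[Li])c1ccc(OCc2ccccc2)c(OCc2ccccc2)c1)c1ccco1 | intermediate (not isolated)
15 | {[(2R,3S)-3-[3,4-bis(benzyloxy)phenyl]-3-(ethynyloxy)-2-(furan-2-yl)propyl]oxy}triisopropylsilane | CC(C)[Si](C(C)C)(C(C)C)OC[C@H]([C@H](OC#C)c1ccc(OCc2ccccc2)c(OCc2ccccc2)c1)c1ccco1 | intermediate (key-step precursor)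
16 | 2-aryl-3-(silyloxymethyl)-2,3-dihydrofuro[2,3-c]oxepine, oxepine oxygen bridging the future C6 and C7, sp3 carbons configured as in 18 | CC(C)[Si](C(C)C)(C(C)C)OC[C@H]1C2=CC=COC=C2O[C@@H]1c1ccc(OCc2ccccc2)c(OCc2ccccc2)c1 | intermediate (not isolated)
17 | 6,7-arene oxide of 18 (6,7-epoxy-6,7-dihydrobenzofuran; epoxide carbons unassigned, both lost on aromatisation) | CC(C)[Si](C(C)C)(C(C)C)OC[C@H]1C2=C(O[C@@H]1c1ccc(OCc3ccccc3)c(OCc3ccccc3)c1)C1OC1C=C2 | intermediate (not isolated)
18 | (2S,3R)-2-[3,4-bis(benzyloxy)phenyl]-3-{[(triisopropylsilyl)oxy]methyl}-2,3-dihydro-1-benzofuran-7-ol | CC(C)[Si](C(C)C)(C(C)C)OC[C@H]1c2cccc(O)c2O[C@@H]1c1ccc(OCc2ccccc2)c(OCc2ccccc2)c1 | intermediate (key-step product)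
19 | {[(2S,3R)-7-(benzyloxy)-2-[3,4-bis(benzyloxy)phenyl]-2,3-dihydro-1-benzofuran-3-yl]methoxy}triisopropylsilane | CC(C)[Si](C(C)C)(C(C)C)OC[C@H]1c2cccc(OCc3ccccc3)c2O[C@@H]1c1ccc(OCc2ccccc2)c(OCc2ccccc2)c1 | intermediate
20 | [(2S,3R)-7-(benzyloxy)-2-[3,4-bis(benzyloxy)phenyl]-2,3-dihydro-1-benzofuran-3-yl]methanol | OC[C@H]1c2cccc(OCc3ccccc3)c2O[C@@H]1c1ccc(OCc2ccccc2)c(OCc2ccccc2)c1 | intermediate
21 | (2S,3S)-7-(benzyloxy)-2-[3,4-bis(benzyloxy)phenyl]-2,3-dihydro-1-benzofuran-3-carbaldehyde | O=C[C@H]1c2cccc(OCc3ccccc3)c2O[C@@H]1c1ccc(OCc2ccccc2)c(OCc2ccccc2)c1 | intermediate (not isolated)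
22 | (2S,3S)-7-(benzyloxy)-2-[3,4-bis(benzyloxy)phenyl]-2,3-dihydro-1-benzofuran-3-carboxylic acid | OC(=O)[C@H]1c2cccc(OCc3ccccc3)c2O[C@@H]1c1ccc(OCc2ccccc2)c(OCc2ccccc2)c1 | intermediate
23 | (R)-3-(3,4-dihydroxyphenyl)lactic acid (danshensu) | O[C@H](Cc1ccc(O)c(O)c1)C(=O)O | starting material
24 | 4-methoxybenzyl (2R)-3-{3,4-bis[(4-methoxybenzyl)oxy]phenyl}-2-hydroxypropanoate | O[C@H](Cc1ccc(OCc2ccc(OC)cc2)c(OCc2ccc(OC)cc2)c1)C(=O)OCc1ccc(OC)cc1 | intermediate
25 | 4-methoxybenzyl (2R)-2-(acryloyloxy)-3-{3,4-bis[(4-methoxybenzyl)oxy]phenyl}propanoate | C=CC(=O)O[C@H](Cc1ccc(OCc2ccc(OC)cc2)c(OCc2ccc(OC)cc2)c1)C(=O)OCc1ccc(OC)cc1 | intermediate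
26 | (2S,3S)-7-(benzyloxy)-2-[3,4-bis(benzyloxy)phenyl]-4-[(E)-3-{[(2R)-1-[(4-methoxybenzyl)oxy]-3-{3,4-bis[(4-methoxybenzyl)oxy]phenyl}-1-oxopropan-2-yl]oxy}-3-oxoprop-1-en-1-yl]-2,3-dihydro-1-benzofuran-3-carboxylic acid | OC(=O)[C@H]1c2c(/C=C/C(=O)O[C@H](Cc3ccc(OCc4ccc(OC)cc4)c(OCc4ccc(OC)cc4)c3)C(=O)OCc3ccc(OC)cc3)ccc(OCc3ccccc3)c2O[C@@H]1c1ccc(OCc2ccccc2)c(OCc2ccccc2)c1 | intermediate
27 | methyl ester of 26 | COC(=O)[C@H]1c2c(/C=C/C(=O)O[C@H](Cc3ccc(OCc4ccc(OC)cc4)c(OCc4ccc(OC)cc4)c3)C(=O)OCc3ccc(OC)cc3)ccc(OCc3ccccc3)c2O[C@@H]1c1ccc(OCc2ccccc2)c(OCc2ccccc2)c1 | intermediate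
28 | monomethyl lithospermate | COC(=O)[C@H]1c2c(/C=C/C(=O)O[C@H](Cc3ccc(O)c(O)c3)C(=O)O)ccc(O)c2O[C@@H]1c1ccc(O)c(O)c1 | target

**Step count and risks**

Total steps: 15. Longest linear sequence: 13 (steps 1–10, then 13–15); the acrylate 25 is made in 2 steps (11, 12).

The three steps most likely to fail:

Step 7 (key step). The gold-bound ketene-oxonium may ionise at the p-alkoxybenzylic C–O bond, be hydrated by traces of water, or be attacked by the catechol ether ring instead of the furan, and the ethynyl ether may rearrange thermally before the catalyst acts. The fallback buys ring B as a bromoarene and closes O1–C7a by an Ullmann etherification; it sets out from 2 and 5 and returns to the route at 19. Commercial 2-bromo-3-hydroxybenzaldehyde would be O-benzylated (BnBr, K2CO3, DMF) to 3-(benzyloxy)-2-bromobenzaldehyde F1, homologated by Van Leusen reductive cyanation (TosMIC, t-BuOK, DME, −40 °C; then MeOH, reflux) to the arylacetonitrile F2, and hydrolysed (KOH, EtOH/H2O, reflux) to the arylacetic acid F3. Acylation of 2 under the conditions of step 1 would give the arylacetyl imide F4, the boron aldol with 5 under the conditions of step 2 the syn-aldol adduct F5, LiBH4 the diol F6, and TIPSCl with imidazole the primary silyl ether F7. Intramolecular copper-catalysed O-arylation of the secondary alcohol (CuI, 3,4,7,8-tetramethyl-1,10-phenanthroline, Cs2CO3, toluene, 110 °C) would then close the dihydrofuran ring without touching either stereocentre and deliver 19.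

Step 5. At the potassium alkoxide stage the silyl group may migrate from the primary to the secondary oxygen, which would place the dichlorovinyl group on the wrong oxygen, or the hindered alkoxide may capture dichloroacetylene too slowly. The fallback avoids any alkoxide; it sets out from 10 and returns at 15. Formylation (acetic formic anhydride, pyridine, CH2Cl2, 0 °C) would give the formate F8, dichloromethylenation of the formate carbonyl (PPh3, CCl4, THF, 60 °C) the 2,2-dichlorovinyl ether F9, and n-BuLi (THF, −78 °C) followed by MeOH would take this through 13 and 14 to 15.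

Step 13. The bulky acrylate 25 may insert slowly while the potassium carboxylate of 22 is held at 85 °C, allowing epimerisation at C3, ring opening by β-elimination of the phenoxide, or racemisation of the lactate stereocentre of 25. The fallback forms the ester bond to the lactate last; it sets out from 22 and returns at 27. Olefination of 22 with tert-butyl acrylate under the conditions of step 13 would give the tert-butyl cinnamate acid F10, TMSCHN2 the methyl ester F11, and TFA in CH2Cl2 at 0 °C the cinnamic acid F12. Steglich esterification of this acid with alcohol 24 (EDC·HCl, DMAP, CH2Cl2) would give 27.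

**Further compounds**

F1 | step 7 | 3-(benzyloxy)-2-bromobenzaldehyde | O=Cc1cccc(OCc2ccccc2)c1Br
F2 | step 7 | 2-[3-(benzyloxy)-2-bromophenyl]acetonitrile | N#CCc1cccc(OCc2ccccc2)c1Br
F3 | step 7 | 2-[3-(benzyloxy)-2-bromophenyl]acetic acid | OC(=O)Cc1cccc(OCc2ccccc2)c1Br
F4 | step 7 | (S)-4-benzyl-3-{2-[3-(benzyloxy)-2-bromophenyl]acetyl}-1,3-oxazolidin-2-one | O=C(Cc1cccc(OCc2ccccc2)c1Br)N1[C@@H](Cc2ccccc2)COC1=O
F5 | step 7 | (S)-4-benzyl-3-[(2S,3S)-2-[3-(benzyloxy)-2-bromophenyl]-3-[3,4-bis(benzyloxy)phenyl]-3-hydroxypropanoyl]-1,3-oxazolidin-2-one | O[C@H](c1ccc(OCc2ccccc2)c(OCc2ccccc2)c1)[C@H](c1cccc(OCc2ccccc2)c1Br)C(=O)N1[C@@H](Cc2ccccc2)COC1=O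
F6 | step 7 | (1S,2R)-2-[3-(benzyloxy)-2-bromophenyl]-1-[3,4-bis(benzyloxy)phenyl]propane-1,3-diol | O[C@H](c1ccc(OCc2ccccc2)c(OCc2ccccc2)c1)[C@H](c1cccc(OCc2ccccc2)c1Br)CO
F7 | step 7 | (1S,2R)-2-[3-(benzyloxy)-2-bromophenyl]-1-[3,4-bis(benzyloxy)phenyl]-3-[(triisopropylsilyl)oxy]propan-1-ol | O[C@H](c1ccc(OCc2ccccc2)c(OCc2ccccc2)c1)[C@H](c1cccc(OCc2ccccc2)c1Br)CO[Si](C(C)C)(C(C)C)C(C)C
F8 | step 5 | (1S,2R)-1-[3,4-bis(benzyloxy)phenyl]-2-(furan-2-yl)-3-[(triisopropylsilyl)oxy]propyl formate | CC(C)[Si](C(C)C)(C(C)C)OC[C@H]([C@H](OC=O)c1ccc(OCc2ccccc2)c(OCc2ccccc2)c1)c1ccco1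
F9 | step 5 | {[(2R,3S)-3-[3,4-bis(benzyloxy)phenyl]-3-[(2,2-dichloroethenyl)oxy]-2-(furan-2-yl)propyl]oxy}triisopropylsilane | CC(C)[Si](C(C)C)(C(C)C)OC[C@H]([C@H](OC=C(Cl)Cl)c1ccc(OCc2ccccc2)c(OCc2ccccc2)c1)c1ccco1
F10 | step 13 | (2S,3S)-7-(benzyloxy)-2-[3,4-bis(benzyloxy)phenyl]-4-[(E)-3-(tert-butoxy)-3-oxoprop-1-en-1-yl]-2,3-dihydro-1-benzofuran-3-carboxylic acid | OC(=O)[C@H]1c2c(/C=C/C(=O)OC(C)(C)C)ccc(OCc3ccccc3)c2O[C@@H]1c1ccc(OCc2ccccc2)c(OCc2ccccc2)c1
F11 | step 13 | methyl (2S,3S)-7-(benzyloxy)-2-[3,4-bis(benzyloxy)phenyl]-4-[(E)-3-(tert-butoxy)-3-oxoprop-1-en-1-yl]-2,3-dihydro-1-benzofuran-3-carboxylate | COC(=O)[C@H]1c2c(/C=C/C(=O)OC(C)(C)C)ccc(OCc3ccccc3)c2O[C@@H]1c1ccc(OCc2ccccc2)c(OCc2ccccc2)c1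
F12 | step 13 | (E)-3-[(2S,3S)-7-(benzyloxy)-2-[3,4-bis(benzyloxy)phenyl]-3-(methoxycarbonyl)-2,3-dihydro-1-benzofuran-4-yl]prop-2-enoic acid | COC(=O)[C@H]1c2c(/C=C/C(=O)O)ccc(OCc3ccccc3)c2O[C@@H]1c1ccc(OCc2ccccc2)c(OCc2ccccc2)c1
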